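A small charge of G turns a much larger charge of J into X, 100 J for each G in the west run. G is a catalyst: it comes back after each turn. My first guess is therefore that G works like a clock, with the flask passing through the same states at a speed proportional to [G].

| flask | J | G | time |
|---|---|---|---|
| west | 0.150 M | 0.00150 M |  |
| north-east | 0.0600 M | 0.00150 M |  |
| north-west | 0.220 M | 0.00150 M |  |
| south | 0.150 M | 0.00450 M |  |
| south-east | 0.0500 M | 0.00300 M | 21 min |

| run | time / min | [X] / M |
|---|---|---|
| west run | 0.75 | 0.0031 |
| west run | 2.3 | 0.0069 |
| west run | 4.4 | 0.0151 |
| west run | 6.9 | 0.0223 |
| west run | 9.9 | 0.0310 |
| west run | 13 | 0.0411 |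
| west run | 17 | 0.0503 |
| west run | 21 | 0.0616 |
| north-east run | 0.75 | 8 × 10⁻⁴ |
| north-east run | 2.3 | 0.0033 |
| north-east run | 4.4 | 0.0092 |
| north-east run | 6.9 | 0.0127 |
| north-east run | 9.9 | 0.0165 |
| north-east run | 13 | 0.0237 |
| north-east run | 17 | 0.0285 |
| north-east run | 21 | 0.0329 |
| north-west run | 0.75 | 0.0020 |
| north-west run | 2.3 | 0.0104 |
| north-west run | 4.4 | 0.0179 |
| north-west run | 6.9 | 0.0299 |
| north-west run | 9.9 | 0.0399 |
| north-west run | 13 | 0.0520 |
| north-west run | 17 | 0.0665 |
| north-west run | 21 | 0.0803 |
| south run | 0.75 | 0.0109 |
| south run | 2.3 | 0.0307 |
| south run | 4.4 | 0.0558 |
| south run | 6.9 | 0.0803 |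
| south run | 9.9 | 0.1042 |
| south run | 13 | 0.1216 |
| south run | 17 | 0.1376 |
| south run | 21 | 0.1450 |

(readings scatter by 8 × 10⁻⁴ M)

* apparent order in [G] of the starting rate, round the charge of the west run (the rate where two percent of its J have turned into X)
* apparent order in [J] of the starting rate, round the charge of the west run (the rate where two percent of its J have turned into X) (one fixed amount of X, the same in the runs compared)
* the north-east run starts with 0.0900 M less of J than the west run, and with no X. Compared where both hold the same amount of J, once fifteen percent of what the north-east run was charged with has turned into X, is the north-east run faster, slower or alike (within a tenth)?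
* X in the south-east run at 21 min, as a share of the J charged

- Overall: J -> X, with G as catalyst.
- Constant volume, constant temperature.
- The analysis sees a species whether free or bound.
- An order is taken over about fifteen percent of the charge, up and down.

The west and south runs start with the same [J], and their [G] differs by a factor of 3.00. They arrive at close readings of X, 0.0310 M and 0.0307 M, but the west run takes 9.9 min and the south run 2.3 min. So the south clock is faster by a factor of 4.30, which is more than [G] grew. Speed is therefore not proportional to the G charged. Suppose instead that a fixed amount of G does no work, so that speed follows the charge minus that amount, the working G. Requiring the two working amounts to stand in the measured factor gives, as a reading, 5.92 × 10⁻⁴ M. I call this the dead G, the amount to take from the charge of each flask here before it counts.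

A clock also needs a flask to respond to the J it holds and not to the X it has made. At the same [G], the north-west run between 17 min and 21 min holds [J] near 0.147 M beside 0.0734 M of X, and makes X at 0.00345 M min⁻¹. The west run over its first 4.4 min, with [J] near 0.142 M, makes X at 0.00343 M min⁻¹. I therefore treat a run charged with less J as the late part of a run charged with more, at the same working G.

The south-east run then follows from the south run. The working G of the south-east run is 0.00241 M against 0.00391 M in the south run, so the south-east clock runs at 0.616 of the south clock. The south run passes through [J] = 0.0500 M at about 9.37 min, so 21 min in the south-east run ends at 22.3 min on the south clock, past its last reading at 21 min. Over its last two readings, the J left in the south run falls with a time constant read as 4.40 min. Extending that tail, I commit to 92.6% of the charge as X.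

The forecast gives 1.3 for the order in [G], 0.6 for the order in [J], alike and 90%, saying “So there is no visible inhibition or catalyst decay”, and its last figure lies below mine.

The flask gives 93.8% for the south-east run at 21 min, with 1.6 for the order in [G], 0.60 for the order in [J], and alike. These are its steps:

    G + J → X + G (84.00 M⁻¹ min⁻¹)
    2 J ⇌ J2, settled at all times (28.00 M⁻¹)
    G + Qe → Xi

Qe takes G at once into Xi, as a catalyst poison does. The dead G serves once more at the west charge: with it held fixed, a small change in [G] changes the working G, 9.08 × 10⁻⁴ M, by the same amount, so the order in [G] there is, on my reading, the charge over the working G, 1.65.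

The data stem from a simulated flask on assumed constants.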